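Ligraminol D has one stereocentre, C8, which bears the ether oxygen O4' of ring B (the guaiacyl ring with the hydroxypropyl chain), the carbinol carbon C9 and the benzylic methylene C7 of ring A (the veratryl ring). The plan hides C8 in a flat C7=C8 double bond and raises C9 to a carboxylic acid, so that the acid can hold a chiral iridium catalyst next to the olefin. The precursor is therefore a (Z)-2-aryloxy-3-arylacrylic acid, assembled from a ring B aryloxyacetic acid and veratraldehyde. One enantioselective hydrogenation then sets C8 as S, and a final hydride reduction turns C9 into the alcohol.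

Key step: step 5

Assumption: the (Sa,S) form of the iridium complex is taken to deliver hydrogen to the face of the Z olefin that gives the S acid; if a trial run shows the opposite sense, the (Ra,R) antipode of the same complex is used with nothing else changed.

Step 1
Reactants: 1 dihydroconiferyl alcohol [4-(3-hydroxypropyl)-2-methoxyphenol]; 2 tert-butyl bromoacetate
Product: 3 tert-butyl 2-[4-(3-hydroxypropyl)-2-methoxyphenoxy]acetate
Conditions: K2CO3 (1.5 equiv), acetone, reflux
Reagents that add atoms: none
Why: Williamson ether synthesis, in which carbonate deprotonates only the phenol (the primary alcohol is far less acidic) and the phenoxide displaces bromide from the activated alpha-bromo ester by SN2, the hindered tert-butyl ester resisting attack at its carbonyl.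

Step 2
Reactants: 3 tert-butyl 2-[4-(3-hydroxypropyl)-2-methoxyphenoxy]acetate
Product: 4 tert-butyl 2-[4-(3-acetoxypropyl)-2-methoxyphenoxy]acetate
Conditions: Ac2O (1.3 equiv), Et3N, DMAP (cat.), CH2Cl2, 0 °C to rt
Reagents that add atoms: acetic anhydride, CC(=O)OC(C)=O
Why: DMAP-catalysed acylation of the only free hydroxyl gives an acetate that keeps the alcohol out of the later anhydride chemistry and that can only exchange with itself in hot acetic anhydride.

Step 3
Reactants: 4 tert-butyl 2-[4-(3-acetoxypropyl)-2-methoxyphenoxy]acetate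
Product: 5 2-[4-(3-acetoxypropyl)-2-methoxyphenoxy]acetic acid
Conditions: TFA, Et3SiH (2.5 equiv), CH2Cl2, 0 °C to rt
Reagents that add atoms: none
Why: Acidolysis of the tert-butyl ester by alkyl-oxygen cleavage frees the acid while the primary acetate and the aryl ethers tolerate TFA, and the silane reduces the tert-butyl cation so that it cannot alkylate the electron-rich ring B.

Step 4
Reactants: 5 2-[4-(3-acetoxypropyl)-2-methoxyphenoxy]acetic acid; 6 veratraldehyde (3,4-dimethoxybenzaldehyde)
Product: 10 (Z)-2-[4-(3-acetoxypropyl)-2-methoxyphenoxy]-3-(3,4-dimethoxyphenyl)acrylic acid, via mixed anhydride 7 (not isolated), via beta-acetoxy adduct 8 (not isolated), via unsaturated mixed anhydride 9 (not isolated)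
Conditions: Ac2O (4 equiv), Et3N (2 equiv), 110 °C; then H2O, 60 °C; recrystallisation
Reagents that add atoms: none
Why: Perkin-Oglialoro condensation, in which the acetic mixed anhydride 7 of the acid is enolised by the amine and adds to the aldehyde carbon of 6 to make the C7-C8 bond, O-acetylation to 8 and E1cB loss of acetate give the conjugated anhydride 9 that water hydrolyses to 10, and the ring A aryl ends trans to the carboxyl (Z), the less crowded and thermodynamically preferred geometry, with any E isomer removed by the recrystallisation.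

Step 5
Reactants: 10 (Z)-2-[4-(3-acetoxypropyl)-2-methoxyphenoxy]-3-(3,4-dimethoxyphenyl)acrylic acid
Product: 11 (S)-2-[4-(3-acetoxypropyl)-2-methoxyphenoxy]-3-(3,4-dimethoxyphenyl)propanoic acid
Conditions: H2 (6 atm), [Ir(cod)(ligand)][B(3,5-(CF3)2C6H3)4] (1 mol %; cod = 1,5-cyclooctadiene; ligand = 7-[bis(3,5-di-tert-butylphenyl)phosphino]-7'-[(4S)-4-benzyl-4,5-dihydrooxazol-2-yl]-1,1'-spirobiindane of Sa axial configuration), Et3N (0.5 equiv), MeOH, rt to 40 °C; then dilute aq. HCl
Reagents that add atoms: none
Why: Once the amine has deprotonated it, the acid of 10 coordinates through a carboxylate oxygen to the iridium hydride that forms from the precatalyst under H2, so the neighbouring C7=C8 bond sits on the same metal centre; insertion of the olefin into Ir-H places one hydrogen on C7 and hydrogenolysis of the C8-Ir bond places the second on C8. The closest known reaction type is the iridium spiro phosphine-oxazoline catalysed enantioselective hydrogenation of alpha-aryloxy and alpha-alkoxy alpha,beta-unsaturated carboxylic acids. No ring is closed in this step. The new stereocentre C8 is set as S by the catalyst alone, since 10 is achiral and the spiro ligand leaves only one face of the chelated olefin open to the metal hydride. The step needs enantioface selectivity, which is secured by the single Z geometry of 10 and by its free carboxyl group as the anchor. It also needs chemoselectivity, which follows because the two electron-rich arenes, the aryl vinyl ether C-O bond and the remote acetate do not react with this homogeneous catalyst.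

Step 6
Reactants: 11 (S)-2-[4-(3-acetoxypropyl)-2-methoxyphenoxy]-3-(3,4-dimethoxyphenyl)propanoic acid
Product: 12 Ligraminol D [(S)-3-(3,4-dimethoxyphenyl)-2-[4-(3-hydroxypropyl)-2-methoxyphenoxy]propan-1-ol]
Conditions: LiAlH4 (3.5 equiv), THF, 0 °C to rt; then H2O, aq. NaOH (Fieser work-up)
Reagents that add atoms: none
Why: Lithium aluminium hydride reduction takes the C9 carboxylate to the primary alcohol and cleaves the side-chain acetate in the same operation, and because no bond to C8 is broken and CH2OH keeps the priority rank of CO2H, the S configuration and its descriptor carry over unchanged.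

Compound list
1 | dihydroconiferyl alcohol, 4-(3-hydroxypropyl)-2-methoxyphenol | COc1cc(CCCO)ccc1O | starting material
2 | tert-butyl bromoacetate | BrCC(=O)OC(C)(C)C | starting material
3 | tert-butyl 2-[4-(3-hydroxypropyl)-2-methoxyphenoxy]acetate | COc1cc(CCCO)ccc1OCC(=O)OC(C)(C)C | intermediate
4 | tert-butyl 2-[4-(3-acetoxypropyl)-2-methoxyphenoxy]acetate | COc1cc(CCCOC(C)=O)ccc1OCC(=O)OC(C)(C)C | intermediate
5 | 2-[4-(3-acetoxypropyl)-2-methoxyphenoxy]acetic acid | COc1cc(CCCOC(C)=O)ccc1OCC(=O)O | intermediate
6 | veratraldehyde, 3,4-dimethoxybenzaldehyde | COc1ccc(C=O)cc1OC | starting material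
7 | acetic mixed anhydride of acid 5 | COc1cc(CCCOC(C)=O)ccc1OCC(=O)OC(C)=O | intermediate
8 | acetic mixed anhydride of 3-acetoxy-2-[4-(3-acetoxypropyl)-2-methoxyphenoxy]-3-(3,4-dimethoxyphenyl)propanoic acid, diastereomer mixture | COc1ccc(C(OC(C)=O)C(Oc2ccc(CCCOC(C)=O)cc2OC)C(=O)OC(C)=O)cc1OC | intermediate
9 | acetic mixed anhydride of (Z)-acrylic acid 10 | COc1ccc(/C=C(\Oc2ccc(CCCOC(C)=O)cc2OC)C(=O)OC(C)=O)cc1OC | intermediate
10 | (Z)-2-[4-(3-acetoxypropyl)-2-methoxyphenoxy]-3-(3,4-dimethoxyphenyl)acrylic acid | COc1ccc(/C=C(\Oc2ccc(CCCOC(C)=O)cc2OC)C(=O)O)cc1OC | intermediate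
11 | (S)-2-[4-(3-acetoxypropyl)-2-methoxyphenoxy]-3-(3,4-dimethoxyphenyl)propanoic acid | COc1ccc(C[C@@H](C(=O)O)Oc2ccc(CCCOC(C)=O)cc2OC)cc1OC | intermediate
12 | Ligraminol D, (S)-3-(3,4-dimethoxyphenyl)-2-[4-(3-hydroxypropyl)-2-methoxyphenoxy]propan-1-ol | COc1ccc(C[C@@H](CO)Oc2ccc(CCCO)cc2OC)cc1OC | target

Total step count: 6 steps.
Longest linear sequence: 6 steps (1 to 3 to 4 to 5 to 10 to 11 to 12); compounds 2 and 6 are bought and enter at steps 1 and 4.

Steps most likely to fail

Step 4. The mixed anhydride may enolise too slowly to add to an electron-rich, weakly electrophilic aldehyde, so that tar forms at the temperature needed, and the olefin geometry may not be fully controlled. The fallback sets out from 3 and comes back at 10. Two equivalents of LDA (THF, -78 °C) should turn 3 into its alkoxide ester enolate, which adds to 6 to give tert-butyl 2-[4-(3-hydroxypropyl)-2-methoxyphenoxy]-3-(3,4-dimethoxyphenyl)-3-hydroxypropanoate F1 as a diastereomer mixture of no consequence. Ac2O, Et3N and DMAP then acetylate both hydroxyls to tert-butyl 3-acetoxy-2-[4-(3-acetoxypropyl)-2-methoxyphenoxy]-3-(3,4-dimethoxyphenyl)propanoate F2. DBU in toluene eliminates the benzylic acetate (E1cB) to tert-butyl (Z)-2-[4-(3-acetoxypropyl)-2-methoxyphenoxy]-3-(3,4-dimethoxyphenyl)acrylate F3. Cold TFA in CH2Cl2 under a nitrogen sweep cleaves the tert-butyl ester and rejoins the route at 10.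

Step 5. Enantioface discrimination may be insufficient, or turnover may stall because the ortho-methoxy aryloxy group crowds the carboxylate chelate. The fallback sets out from 10 and comes back at 11. Hydrogenation over Pd/C (H2 1 atm, EtOAc) should give racemic 2-[4-(3-acetoxypropyl)-2-methoxyphenoxy]-3-(3,4-dimethoxyphenyl)propanoic acid F4. Classical resolution by fractional crystallisation with 1-phenylethylamine (whichever enantiomer makes the salt of the S acid the less soluble one) gives the 1-phenylethylammonium salt of the S acid F5. Dilute aq. HCl liberates the acid and rejoins the route at 11.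

Step 6. Configuration at C8 may erode through an enolisable aldehyde-level intermediate, or the reduction may stall at a poorly soluble lithium carboxylate. The fallback sets out from 11 and comes back at 12. BH3·SMe2 (THF, 0 °C to rt) reduces only the carboxylic acid, through an acyloxyborane, to (S)-3-[4-[[1-(3,4-dimethoxyphenyl)-3-hydroxypropan-2-yl]oxy]-3-methoxyphenyl]propyl acetate F6. K2CO3 in MeOH then removes the acetate and rejoins the route at 12.

Further compounds
F1 | step 4 | tert-butyl 2-[4-(3-hydroxypropyl)-2-methoxyphenoxy]-3-(3,4-dimethoxyphenyl)-3-hydroxypropanoate, diastereomer mixture | COc1ccc(C(O)C(Oc2ccc(CCCO)cc2OC)C(=O)OC(C)(C)C)cc1OC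
F2 | step 4 | tert-butyl 3-acetoxy-2-[4-(3-acetoxypropyl)-2-methoxyphenoxy]-3-(3,4-dimethoxyphenyl)propanoate, diastereomer mixture | COc1ccc(C(OC(C)=O)C(Oc2ccc(CCCOC(C)=O)cc2OC)C(=O)OC(C)(C)C)cc1OC
F3 | step 4 | tert-butyl (Z)-2-[4-(3-acetoxypropyl)-2-methoxyphenoxy]-3-(3,4-dimethoxyphenyl)acrylate | COc1ccc(/C=C(\Oc2ccc(CCCOC(C)=O)cc2OC)C(=O)OC(C)(C)C)cc1OC
F4 | step 5 | racemic 2-[4-(3-acetoxypropyl)-2-methoxyphenoxy]-3-(3,4-dimethoxyphenyl)propanoic acid | COc1ccc(CC(C(=O)O)Oc2ccc(CCCOC(C)=O)cc2OC)cc1OC
F5 | step 5 | 1-phenylethylammonium (S)-2-[4-(3-acetoxypropyl)-2-methoxyphenoxy]-3-(3,4-dimethoxyphenyl)propanoate (the amine, a single enantiomer, is drawn without its configuration) | COc1ccc(C[C@@H](C(=O)[O-])Oc2ccc(CCCOC(C)=O)cc2OC)cc1OC.CC([NH3+])c1ccccc1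
F6 | step 6 | (S)-3-[4-[[1-(3,4-dimethoxyphenyl)-3-hydroxypropan-2-yl]oxy]-3-methoxyphenyl]propyl acetate | COc1ccc(C[C@@H](CO)Oc2ccc(CCCOC(C)=O)cc2OC)cc1OC
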